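## Retrosynthetic overview

1. The target is a 5,5′-biaryl of a 2,3-cis olivil-type oxolane and a cycloolivil-type tetralin; the biaryl bond is cut last (one-flask borylation / Suzuki coupling / desilylation).
2. Both halves come from one aryl bromide, a bromo oxolane diol; the tetralin half is made from it by acid-induced oxolane opening and Friedel–Crafts reclosure.
3. The benzyl C–C bond and the tertiary carbinol of the oxolane come from aryl-cuprate opening of a spiro-epoxide made from a 2-aryl-3-(silyloxymethyl)-4-methylene-oxolane.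
4. That oxolane is made by a catalytic enantioselective seven-to-five ring contraction of a 2-aryl-5-(silylmethyl)-4,7-dihydro-1,3-dioxepine, which sets the two cis ring stereocentres.
5. Ring order: dioxepine → oxolane → spiro-epoxide → tetralin (one half). Building blocks: catechol, glyoxylic acid, 4-bromofuran-2(5H)-one and Me3SiCH2MgCl.

Assumption: the (S,S) antipode of the chiral acid in step 10 is taken as the one giving the (2R,3R)-oxolane; if the sense is opposite, the (R,R) acid is used.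

Abbreviations: TIPS = tri(propan-2-yl)silyl; ArBr = 3-bromo-5-methoxy-4-(TIPS-oxy)phenyl; ArO = 3-methoxy-4-(TIPS-oxy)phenyl.

## Route

Step 1
Reactants: 1 catechol (benzene-1,2-diol)
Product: 2 guaiacol (2-methoxyphenol)
Conditions: MeI (1.0 equiv), Li2CO3, DMF, 55 °C
Reagents that add atoms: iodomethane (CI)
Why: Williamson mono-O-methylation; the weak base forms only the mono-phenoxide, so the second OH stays free.

Step 2
Reactants: 2 guaiacol; 3 glyoxylic acid
Product: 5 vanillin (4-hydroxy-3-methoxybenzaldehyde), via 4-hydroxy-3-methoxymandelic acid 4 (not isolated)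
Conditions: NaOH aq., 25 °C; then CuSO4 (cat.), O2 (air), NaOH aq., 95 °C; HCl aq.
Reagents that add atoms: none
Why: Electrophilic aromatic hydroxyalkylation para to the phenoxide, then copper-catalysed aerobic oxidative decarboxylation of the mandelate (the technical vanillin sequence).

Step 3
Reactants: 5 vanillin
Product: 6 5-bromovanillin (3-bromo-4-hydroxy-5-methoxybenzaldehyde)
Conditions: Br2, MeOH, 0 °C
Reagents that add atoms: bromine (BrBr)
Why: Electrophilic aromatic bromination at the only free position ortho to the phenol.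

Step 4
Reactants: 6 5-bromovanillin
Product: 7 3-bromo-5-methoxy-4-(TIPS-oxy)benzaldehyde
Conditions: TIPSCl, imidazole, DMF, 40 °C
Reagents that add atoms: chlorotri(propan-2-yl)silane (CC(C)[Si](Cl)(C(C)C)C(C)C)
Why: O-silylation of the acidic phenol; the bulky silyl ether withstands organometallics, mild acid and cross-coupling and is removed by fluoride at the end.

Step 5
Reactants: 2 guaiacol
Product: 8 4-bromo-2-methoxyphenol
Conditions: NBS, MeCN, 0 °C
Reagents that add atoms: N-bromosuccinimide (O=C1CCC(=O)N1Br)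
Why: Electrophilic aromatic bromination para to the stronger donor (OH).

Step 6
Reactants: 8 4-bromo-2-methoxyphenol
Product: 9 (4-bromo-2-methoxyphenoxy)tri(propan-2-yl)silane
Conditions: TIPSCl, imidazole, DMF, 25 °C
Reagents that add atoms: chlorotri(propan-2-yl)silane (CC(C)[Si](Cl)(C(C)C)C(C)C)
Why: O-silylation so that the aryl bromide can later be turned into a Grignard reagent.

Step 7
Reactants: 10 4-bromofuran-2(5H)-one; 11 [(trimethylsilyl)methyl]magnesium chloride
Product: 13 4-[(trimethylsilyl)methyl]furan-2(5H)-one, via organozinc chloride 12 (not isolated)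
Conditions: 11, ZnCl2, THF, 0 °C; then 10, Pd(PPh3)4 (3 mol%), THF, 25–40 °C
Reagents that add atoms: none
Why: Negishi coupling of the β-bromo-butenolide (fast oxidative addition); the organozinc leaves the lactone and its acidic γ-hydrogens alone.

Step 8
Reactants: 13 4-[(trimethylsilyl)methyl]furan-2(5H)-one
Product: 14 (2E)-2-[(trimethylsilyl)methyl]but-2-ene-1,4-diol (the two CH2OH groups cis on the C=C)
Conditions: i-Bu2AlH (4.5 equiv), CH2Cl2, −78 → 0 °C; aq. KNaC4H4O6
Reagents that add atoms: none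
Why: Hydride reduction of the lactone to the diol; the ring fixes the cis relation of the two CH2OH groups needed for a seven-membered acetal.

Step 9
Reactants: 7 3-bromo-5-methoxy-4-(TIPS-oxy)benzaldehyde; 14 (2E)-2-[(trimethylsilyl)methyl]but-2-ene-1,4-diol
Product: 15 rac-2-(ArBr)-5-[(trimethylsilyl)methyl]-4,7-dihydro-1,3-dioxepine
Conditions: pyridinium p-toluenesulfonate (10 mol%), benzene, reflux, Dean–Stark
Reagents that add atoms: none
Why: Acid-catalysed dehydrative acetalisation with a cis-butenediol; the acetal centre is racemic, which does not matter because it is ionised in step 10.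

Step 10
Reactants: 15 rac-2-(ArBr)-5-[(trimethylsilyl)methyl]-4,7-dihydro-1,3-dioxepine
Product: 16 {[(2R,3R)-2-(ArBr)-4-methylideneoxolan-3-yl]methoxy}trimethylsilane (aryl and CH2OSiMe3 cis)
Conditions: (S,S)-IDPi acid [HN(P(=NTf)(O2-BINOL*))2, BINOL* = (S)-3,3′-bis(3,5-(CF3)2C6H3)-1,1′-bi-2-naphtholate] (3 mol%), CH2Cl2, −60 °C; Et3N quench; Et3N-deactivated silica
Reagents that add atoms: none
Why: Proposed new method: the confined chiral acid ionises the acetal C–O bond on the CH= side of the ring (the other ionisation cannot reach a five-membered closure and is reversible); the anion-paired E-oxocarbenium is attacked by the allylsilane carbon of the ring-derived cis alkene through a twist closure that puts aryl and CH2O on the same face (2,3-cis, kinetic); the β-silyl cation collapses to the exocyclic alkene and the silyl group is passed to the freed oxygen, so the net change is a by-product-free seven-to-five ring contraction in which the catalyst's enantioface choice converts the racemic acetal into the (2R,3R) product; the closest known reactions are the Lewis-acid [1,3] O-to-C ring contraction of 4,5-dihydro-1,3-dioxepines to cis-2,3-disubstituted oxolane-3-carbaldehydes, intramolecular Hosomi–Sakurai (silyl-Prins) cyclisations and IDPi-catalysed asymmetric additions of allylsilanes to oxocarbenium ions.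

Step 11
Reactants: 16 {[(2R,3R)-2-(ArBr)-4-methylideneoxolan-3-yl]methoxy}trimethylsilane
Product: 17 {[(3R,6R,7R)-6-(ArBr)-1,5-dioxaspiro[2.4]heptan-7-yl]methoxy}trimethylsilane (epoxide O trans to aryl and CH2O)
Conditions: dimethyldioxirane (1.3 equiv, acetone), CH2Cl2, −20 → 0 °C
Reagents that add atoms: dimethyldioxirane (CC1(C)OO1)
Why: Substrate-controlled dioxirane epoxidation of the 1,1-disubstituted alkene from the face opposite the cis aryl and CH2OSiMe3 groups; this sets the quaternary centre (3R), the later tertiary carbinol.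

Step 12
Reactants: 17 {[(3R,6R,7R)-6-(ArBr)-1,5-dioxaspiro[2.4]heptan-7-yl]methoxy}trimethylsilane; 9 (4-bromo-2-methoxyphenoxy)tri(propan-2-yl)silane
Product: 20 (3S,4R,5R)-5-(ArBr)-4-(hydroxymethyl)-3-(ArO-methyl)oxolan-3-ol, via arylmagnesium bromide 18 (not isolated), via primary trimethylsilyl ether 19 (not isolated)
Conditions: 9 (1.6 equiv), Mg, THF, 45 °C; CuBr·SMe2 (10 mol%), then 17, −40 → −10 °C; H2O/AcOH/THF, 25 °C
Reagents that add atoms: none
Why: Copper-catalysed SN2 opening of the 2,2-disubstituted epoxide at its CH2 terminus by the aryl Grignard reagent (no stereocentre touched, aryl bromide inert at low temperature); the transient silyl ether blocks alkoxide attack on the epoxide and is removed in the mild acid work-up.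

Step 13
Reactants: 20 (3S,4R,5R)-5-(ArBr)-4-(hydroxymethyl)-3-(ArO-methyl)oxolan-3-ol
Product: 21 (2S,3S,4S)-4-(ArBr)-2,3-bis(hydroxymethyl)-7-methoxy-6-(TIPS-oxy)-1,2,3,4-tetrahydronaphthalen-2-ol
Conditions: TfOH (10 mol%), (CF3)2CHOH/CH2Cl2 (1:3), 0 °C; NaHCO3
Reagents that add atoms: none
Why: Acid ionisation of the benzylic oxolane C–O bond and six-ring Friedel–Crafts alkylation para to OMe (the oxolane-to-tetralin reorganisation known for olivil-type lignans); the new benzylic centre (4S) forms with the aryl group trans to the neighbouring CH2OH, both pseudo-equatorial, and the other two centres are untouched.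

Step 14
Reactants: 20 (3S,4R,5R)-5-(ArBr)-4-(hydroxymethyl)-3-(ArO-methyl)oxolan-3-ol; 21 (2S,3S,4S)-4-(ArBr)-2,3-bis(hydroxymethyl)-7-methoxy-6-(TIPS-oxy)-1,2,3,4-tetrahydronaphthalen-2-ol
Product: 24 (2S,3S,4S)-4-[4-hydroxy-3-{2-hydroxy-5-[(2R,3R,4S)-4-hydroxy-4-(4-hydroxy-3-methoxybenzyl)-3-(hydroxymethyl)oxolan-2-yl]-3-methoxyphenyl}-5-methoxyphenyl]-2,3-bis(hydroxymethyl)-7-methoxy-1,2,3,4-tetrahydronaphthalene-2,6-diol (CNP0344108.1), via pinacol boronate 22 (not isolated), via tetrakis-silyl biaryl 23 (not isolated)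
Conditions: 20 (1.05 equiv), B2pin2, KOAc, Pd(dppf)Cl2 (4 mol%), 1,4-dioxane, 90 °C; then 21 (1.0 equiv), Pd(OAc)2/SPhos (5/10 mol%), K3PO4 aq., 90 °C; then solvent switch to THF, Bu4NF/AcOH (1:1, 6 equiv), 0 → 25 °C
Reagents that add atoms: none
Why: Miyaura borylation, Suzuki–Miyaura coupling and buffered fluoride desilylation in one flask; no stereocentre is touched, the silyl ethers keep the phenols from forming quinone methides under hot base, and the doubly ortho-substituted biaryl axis rotates freely.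

## Compound list

1 | catechol | Oc1ccccc1O | starting material
2 | guaiacol | COc1ccccc1O | intermediate
3 | glyoxylic acid | O=CC(=O)O | starting material
4 | 4-hydroxy-3-methoxymandelic acid (racemic) | COc1cc(C(O)C(=O)O)ccc1O | intermediate
5 | vanillin | COc1cc(C=O)ccc1O | intermediate
6 | 5-bromovanillin | COc1cc(C=O)cc(Br)c1O | intermediate
7 | 3-bromo-5-methoxy-4-(TIPS-oxy)benzaldehyde | COc1cc(C=O)cc(Br)c1O[Si](C(C)C)(C(C)C)C(C)C | intermediate
8 | 4-bromo-2-methoxyphenol | COc1cc(Br)ccc1O | intermediate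
9 | (4-bromo-2-methoxyphenoxy)tri(propan-2-yl)silane | COc1cc(Br)ccc1O[Si](C(C)C)(C(C)C)C(C)C | intermediate
10 | 4-bromofuran-2(5H)-one | BrC1=CC(=O)OC1 | starting material
11 | [(trimethylsilyl)methyl]magnesium chloride | C[Si](C)(C)C[Mg]Cl | starting material
12 | chloro[(trimethylsilyl)methyl]zinc | C[Si](C)(C)C[Zn]Cl | intermediate
13 | 4-[(trimethylsilyl)methyl]furan-2(5H)-one | C[Si](C)(C)CC1=CC(=O)OC1 | intermediate
14 | (2E)-2-[(trimethylsilyl)methyl]but-2-ene-1,4-diol | OC/C(C[Si](C)(C)C)=C\CO | intermediate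
15 | rac-2-(ArBr)-5-[(trimethylsilyl)methyl]-4,7-dihydro-1,3-dioxepine | COc1cc(C2OCC=C(C[Si](C)(C)C)CO2)cc(Br)c1O[Si](C(C)C)(C(C)C)C(C)C | intermediate
16 | {[(2R,3R)-2-(ArBr)-4-methylideneoxolan-3-yl]methoxy}trimethylsilane | C=C1CO[C@@H](c2cc(OC)c(O[Si](C(C)C)(C(C)C)C(C)C)c(Br)c2)[C@H]1CO[Si](C)(C)C | intermediate
17 | {[(3R,6R,7R)-6-(ArBr)-1,5-dioxaspiro[2.4]heptan-7-yl]methoxy}trimethylsilane | C1[C@@]2(O1)CO[C@@H](c3cc(OC)c(O[Si](C(C)C)(C(C)C)C(C)C)c(Br)c3)[C@H]2CO[Si](C)(C)C | intermediate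
18 | [3-methoxy-4-(TIPS-oxy)phenyl]magnesium bromide | COc1cc([Mg]Br)ccc1O[Si](C(C)C)(C(C)C)C(C)C | intermediate
19 | (3S,4R,5R)-5-(ArBr)-3-(ArO-methyl)-4-{[(trimethylsilyl)oxy]methyl}oxolan-3-ol | COc1cc(C[C@@]2(O)CO[C@@H](c3cc(OC)c(O[Si](C(C)C)(C(C)C)C(C)C)c(Br)c3)[C@H]2CO[Si](C)(C)C)ccc1O[Si](C(C)C)(C(C)C)C(C)C | intermediate
20 | (3S,4R,5R)-5-(ArBr)-4-(hydroxymethyl)-3-(ArO-methyl)oxolan-3-ol | COc1cc(C[C@@]2(O)CO[C@@H](c3cc(OC)c(O[Si](C(C)C)(C(C)C)C(C)C)c(Br)c3)[C@H]2CO)ccc1O[Si](C(C)C)(C(C)C)C(C)C | intermediate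
21 | (2S,3S,4S)-4-(ArBr)-2,3-bis(hydroxymethyl)-7-methoxy-6-(TIPS-oxy)-1,2,3,4-tetrahydronaphthalen-2-ol | COc1cc([C@H]2c3cc(O[Si](C(C)C)(C(C)C)C(C)C)c(OC)cc3C[C@@](O)(CO)[C@@H]2CO)cc(Br)c1O[Si](C(C)C)(C(C)C)C(C)C | intermediate
22 | pinacol boronate of 20 (Bpin in place of Br) | COc1cc(C[C@@]2(O)CO[C@@H](c3cc(OC)c(O[Si](C(C)C)(C(C)C)C(C)C)c(B4OC(C)(C)C(C)(C)O4)c3)[C@H]2CO)ccc1O[Si](C(C)C)(C(C)C)C(C)C | intermediate
23 | tetrakis-O-TIPS ether of the target (all four phenols silylated) | COc1cc(C[C@@]2(O)CO[C@@H](c3cc(OC)c(O[Si](C(C)C)(C(C)C)C(C)C)c(-c4cc([C@H]5c6cc(O[Si](C(C)C)(C(C)C)C(C)C)c(OC)cc6C[C@@](O)(CO)[C@@H]5CO)cc(OC)c4O[Si](C(C)C)(C(C)C)C(C)C)c3)[C@H]2CO)ccc1O[Si](C(C)C)(C(C)C)C(C)C | intermediate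
24 | CNP0344108.1 (name as in step 14) | COc1cc(C[C@@]2(O)CO[C@@H](c3cc(OC)c(O)c(-c4cc([C@H]5c6cc(O)c(OC)cc6C[C@@](O)(CO)[C@@H]5CO)cc(OC)c4O)c3)[C@H]2CO)ccc1O | target

## Step count and risks

Total steps: 14. Longest linear sequence: 10 (steps 1, 2, 3, 4, 9, 10, 11, 12, 13, 14).

Most likely to fail:

Step 10 (the new ring contraction). Risks are a slow five-membered closure, protodesilylation of the allylsilane, low enantioselectivity or formation of the trans isomer. The known-chemistry fallback sets out from aldehyde 7 and returns at 16 by an auxiliary-controlled anti-aldol route. (4R)-4-Benzyl-1,3-oxazolidin-2-one is N-acylated (n-BuLi, 3-(chloromethyl)but-3-enoyl chloride) to the imide (4R)-4-benzyl-3-[3-(chloromethyl)but-3-enoyl]-1,3-oxazolidin-2-one F1. Magnesium-halide-catalysed anti-aldol addition to 7 (MgCl2 10 mol%, Et3N, Me3SiCl, EtOAc; then CF3CO2H/MeOH) gives the anti-aldol adduct F2, the chelated enolate being attacked on the face away from the auxiliary benzyl group. Intramolecular allylic etherification (Pd(PPh3)4, Et3N, THF) closes the ring to the cis oxolane imide F3. LiBH4 (THF/H2O) removes the auxiliary to give the oxolane methanol F4, and Me3SiCl/imidazole returns to 16.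

Step 13 (acid rearrangement to the tetralin). The flanked, twisted silyloxy group and the bromine make the benzylic cation hard to reach, and fragmentation or ionisation of the tertiary alcohol can compete. The fallback sets out from 20 and returns at 24. The silyl groups are removed first (Bu4NF/AcOH) to give the free bisphenol oxolane F5, whose para-hydroxybenzylic C–O bond ionises under the mild acid known for the olivil-to-cycloolivil change (aq. HCO2H, 25 °C), giving the free-phenol bromotetralin F6. F6 then takes the place of 21 in the borylation/Suzuki sequence with 20 (via 22) to give the bis-silyl biaryl F7, and Bu4NF/AcOH gives 24.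

Step 14 (borylation, coupling and desilylation in one flask). Risks are homocoupling, two bulky ortho-silyloxy groups at the new bond, and three operations on unprotected polyols. The fallback sets out from 16 and returns at 23 (then 24) by moving the biaryl union upstream. Borylation of the non-polar alkene 16 (B2pin2, KOAc, Pd(dppf)Cl2) gives the isolable alkene pinacol boronate F8. Suzuki coupling with 21 (Pd(OAc)2/SPhos, K3PO4 aq.; the primary trimethylsilyl ether is lost) gives the biaryl methylene-oxolane F9, and dimethyldioxirane gives the biaryl spiro-epoxide F10. After in-flask per-trimethylsilylation (Me3SiCl, Et3N), copper-catalysed opening with 18 and mild acid work-up gives 23, and Bu4NF/AcOH gives 24.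

Further compounds

F1 | step 10 | (4R)-4-benzyl-3-[3-(chloromethyl)but-3-enoyl]-1,3-oxazolidin-2-one | C=C(CCl)CC(=O)N1[C@H](Cc2ccccc2)COC1=O
F2 | step 10 | (4R)-4-benzyl-3-{(2S)-2-[(R)-(ArBr)(hydroxy)methyl]-3-(chloromethyl)but-3-enoyl}-1,3-oxazolidin-2-one | O[C@@H](c1cc(OC)c(O[Si](C(C)C)(C(C)C)C(C)C)c(Br)c1)[C@H](C(=C)CCl)C(=O)N1[C@H](Cc2ccccc2)COC1=O
F3 | step 10 | (4R)-4-benzyl-3-{[(2R,3S)-2-(ArBr)-4-methylideneoxolan-3-yl]carbonyl}-1,3-oxazolidin-2-one | C=C1CO[C@@H](c2cc(OC)c(O[Si](C(C)C)(C(C)C)C(C)C)c(Br)c2)[C@H]1C(=O)N3[C@H](Cc4ccccc4)COC3=O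
F4 | step 10 | [(2R,3R)-2-(ArBr)-4-methylideneoxolan-3-yl]methanol | C=C1CO[C@@H](c2cc(OC)c(O[Si](C(C)C)(C(C)C)C(C)C)c(Br)c2)[C@H]1CO
F5 | step 13 | (3S,4R,5R)-5-(3-bromo-4-hydroxy-5-methoxyphenyl)-3-(4-hydroxy-3-methoxybenzyl)-4-(hydroxymethyl)oxolan-3-ol | COc1cc(C[C@@]2(O)CO[C@@H](c3cc(OC)c(O)c(Br)c3)[C@H]2CO)ccc1O
F6 | step 13 | (2S,3S,4S)-4-(3-bromo-4-hydroxy-5-methoxyphenyl)-2,3-bis(hydroxymethyl)-7-methoxy-1,2,3,4-tetrahydronaphthalene-2,6-diol | COc1cc([C@H]2c3cc(O)c(OC)cc3C[C@@](O)(CO)[C@@H]2CO)cc(Br)c1O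
F7 | step 13 | bis-O-TIPS ether of the target (the two phenols of the oxolane half silylated) | COc1cc(C[C@@]2(O)CO[C@@H](c3cc(OC)c(O[Si](C(C)C)(C(C)C)C(C)C)c(-c4cc([C@H]5c6cc(O)c(OC)cc6C[C@@](O)(CO)[C@@H]5CO)cc(OC)c4O)c3)[C@H]2CO)ccc1O[Si](C(C)C)(C(C)C)C(C)C
F8 | step 14 | pinacol boronate of 16 (Bpin in place of Br) | C=C1CO[C@@H](c2cc(OC)c(O[Si](C(C)C)(C(C)C)C(C)C)c(B3OC(C)(C)C(C)(C)O3)c2)[C@H]1CO[Si](C)(C)C
F9 | step 14 | biaryl of the (2R,3R)-3-(hydroxymethyl)-4-methylideneoxolane unit and the (2S,3S,4S)-tetralin unit of 21, three phenols as TIPS ethers | C=C1CO[C@@H](c2cc(OC)c(O[Si](C(C)C)(C(C)C)C(C)C)c(-c3cc([C@H]4c5cc(O[Si](C(C)C)(C(C)C)C(C)C)c(OC)cc5C[C@@](O)(CO)[C@@H]4CO)cc(OC)c3O[Si](C(C)C)(C(C)C)C(C)C)c2)[C@H]1CO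
F10 | step 14 | (3R,6R,7R)-spiro-epoxide of F9 (1,5-dioxaspiro[2.4]heptane unit, epoxide O trans to aryl and CH2OH) | C1[C@@]2(O1)CO[C@@H](c3cc(OC)c(O[Si](C(C)C)(C(C)C)C(C)C)c(-c4cc([C@H]5c6cc(O[Si](C(C)C)(C(C)C)C(C)C)c(OC)cc6C[C@@](O)(CO)[C@@H]5CO)cc(OC)c4O[Si](C(C)C)(C(C)C)C(C)C)c3)[C@H]2CO
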